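**Retrosynthetic overview**
- C8 carbinol ⇐ C8 ketone: late hydroxyl-directed reduction, controlled by the C7 tertiary alcohol.
- Pyran ring (ring B, formed last) ⇐ oxa-6π electrocyclisation of a 1-oxatriene with loss of Me2NH; the oxatriene comes from lateral C-acylation of a ring-A enaminone by the side-chain ester.
- Carbocycle (ring A, formed first) ⇐ vinylogous Dieckmann closure onto a lactic-acid-derived dioxolanone; C7 comes from (S)-lactic acid by self-regeneration of the stereocentre, and the C5 chlorine is installed before ring closure.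
- Side chain ⇐ L-isoleucine (two stereocentres bought), chelation-controlled MeMgBr addition (tertiary carbinol), cross-metathesis (E-alkene).

Assumption: the target is read as drawn, i.e. (7S,8R) with a trans-7,8-diol and a (1E,3R,4S,5S) side chain.

**Step 1**
Reactants: 1 L-isoleucine
Product: 2 (2S,3S)-2-hydroxy-3-methylpentanoic acid
Conditions: NaNO2, 1 M H2SO4 (aq), 0 °C → rt
Reagents that add atoms: water (O)
Why: Diazotisation with neighbouring-carboxylate participation (α-lactone, double inversion) replaces NH2 by OH with retention, so both bought stereocentres are kept.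

**Step 2**
Reactants: 2 (2S,3S)-2-hydroxy-3-methylpentanoic acid
Product: 3 (2S,3S)-2-hydroxy-N-methoxy-N,3-dimethylpentanamide
Conditions: MeNH(OMe)·HCl, EDC·HCl, HOBt, N-methylmorpholine, CH2Cl2, 0 °C → rt
Reagents that add atoms: N,O-dimethylhydroxylamine hydrochloride (CNOC.Cl)
Why: Carbodiimide amide coupling gives the Weinreb amide without touching either stereocentre (the free α-hydroxyl is tolerated under HOBt activation).

**Step 3**
Reactants: 3 (2S,3S)-2-hydroxy-N-methoxy-N,3-dimethylpentanamide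
Product: 4 (4S,5S)-4-hydroxy-5-methylhept-1-en-3-one
Conditions: CH2=CHMgBr (3 equiv), THF, −78 → 0 °C; inverse quench into cold 1 M HCl
Reagents that add atoms: vinylmagnesium bromide (C=C[Mg]Br)
Why: Weinreb ketone synthesis, in which the stable magnesium chelate stops at the ketone and the α-alkoxide blocks enolisation, so C4 keeps its configuration (the acidic quench prevents aza-Michael addition of the released amine).

**Step 4**
Reactants: 4 (4S,5S)-4-hydroxy-5-methylhept-1-en-3-one
Product: 5 (3R,4S,5S)-3,5-dimethylhept-1-ene-3,4-diol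
Conditions: MeMgBr (3 equiv), Et2O, −78 °C; aq. NH4Cl
Reagents that add atoms: methylmagnesium bromide (C[Mg]Br)
Why: Chelation-controlled (Cram chelate) Grignard 1,2-addition: Mg bridges the α-alkoxide and the carbonyl and methyl attacks anti to the sec-butyl group, setting the tertiary carbinol as 3R (hydroxyls syn along the sec-butyl···methyl backbone).

**Step 5**
Reactants: 5 (3R,4S,5S)-3,5-dimethylhept-1-ene-3,4-diol
Product: 6 methyl (2E,4R,5S,6S)-4,5-dihydroxy-4,6-dimethyloct-2-enoate
Conditions: methyl acrylate (5 equiv), second-generation Hoveyda–Grubbs catalyst RuCl2(H2IMes)(=CH-C6H4-2-OiPr) (5 mol %), CH2Cl2, 40 °C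
Reagents that add atoms: methyl acrylate (C=CC(=O)OC)
Why: Olefin cross-metathesis between a hindered tertiary allylic alcohol (no homodimerisation) and an electron-poor acrylate gives the E-enoate selectively and touches no stereocentre.

**Step 6**
Reactants: 7 (S)-lactic acid
Product: 8 (2S,5S)-2-tert-butyl-5-methyl-1,3-dioxolan-4-one (cis)
Conditions: t-BuCHO, cat. p-TsOH·H2O, cat. H2SO4, pentane, reflux (Dean–Stark); recrystallise from Et2O/pentane, −78 °C
Reagents that add atoms: pivalaldehyde (CC(C)(C)C=O)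
Why: Acid-catalysed acetalisation favours the cis-dioxolanone, which is purified by crystallisation, so the lactic acid centre fixes the new acetal centre (self-regeneration of stereocentres).

**Step 7**
Reactants: 8 (2S,5S)-2-tert-butyl-5-methyl-1,3-dioxolan-4-one
Product: 9 (2S,5R)-2-tert-butyl-5-methyl-5-(3-methylbut-2-enoyl)-1,3-dioxolan-4-one
Conditions: LiN(iPr)2 (1.05 equiv), THF, −78 °C; cannulate the enolate into 3-methylbut-2-enoyl chloride (1.5 equiv), THF, −78 °C
Reagents that add atoms: 3-methylbut-2-enoyl chloride (CC(C)=CC(Cl)=O)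
Why: C-Acylation of the lithium ester enolate, with the acyl group entering trans to the tert-butyl group, builds the quaternary carbon (future C7) with overall retention under control of the acetal centre; inverse addition prevents γ-deprotonation of the product.

**Step 8**
Reactants: 9 (2S,5R)-2-tert-butyl-5-methyl-5-(3-methylbut-2-enoyl)-1,3-dioxolan-4-one
Product: 10 (2S,5R)-2-tert-butyl-5-(2-chloro-3-methylbut-2-enoyl)-5-methyl-1,3-dioxolan-4-one
Conditions: PhICl2 (1.2 equiv), pyridine (3 equiv), CH2Cl2, 0 °C → rt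
Reagents that add atoms: iodobenzene dichloride (ClI(Cl)c1ccccc1)
Why: α-Chlorination of the enone by chlorine addition and pyridine-mediated E1cB dehydrochlorination installs the C5 chlorine, which also makes the two flanks of the future ring different so that C7 cannot racemise through a symmetric dienolate.

**Step 9**
Reactants: 10 (2S,5R)-2-tert-butyl-5-(2-chloro-3-methylbut-2-enoyl)-5-methyl-1,3-dioxolan-4-one
Product: 11 (6S)-2-chloro-6-hydroxy-3,6-dimethylcyclohex-2-ene-1,5-dione (largely enolised)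
Conditions: LiN(SiMe3)2 (2.3 equiv), THF, −78 → 0 °C; 1 M HCl to pH 3
Reagents that add atoms: none
Why: Vinylogous Dieckmann (Claisen) cyclisation, in which the γ-carbon of the dienolate attacks the acylal carbonyl in a six-membered closure and the tetrahedral intermediate collapses with loss of pivalaldehyde, forms ring A and frees the C7 hydroxyl without involving the quaternary centre.

**Step 10**
Reactants: 11 (6S)-2-chloro-6-hydroxy-3,6-dimethylcyclohex-2-ene-1,5-dione
Product: 12 (4Z,6S)-2-chloro-4-[(dimethylamino)methylidene]-6-hydroxy-3,6-dimethylcyclohex-2-ene-1,5-dione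
Conditions: Me2NCH(OMe)2 (1.3 equiv), CH2Cl2, rt
Reagents that add atoms: N,N-dimethylformamide dimethyl acetal (COC(OC)N(C)C)
Why: Condensation of the doubly activated ring CH2 (α to the ketone and vinylogous to the enone) with the formamide acetal gives the enaminone and brings in C1 at the aldehyde oxidation level.

**Step 11**
Reactants: 12 (4Z,6S)-2-chloro-4-[(dimethylamino)methylidene]-6-hydroxy-3,6-dimethylcyclohex-2-ene-1,5-dione; 6 methyl (2E,4R,5S,6S)-4,5-dihydroxy-4,6-dimethyloct-2-enoate
Product: 15 (7S)-5-chloro-3-[(1E,3R,4S,5S)-3,4-dihydroxy-3,5-dimethylhept-1-en-1-yl]-7-hydroxy-7-methyl-6H-isochromene-6,8(7H)-dione, via C-acylated triketone 13 (not isolated), via 2H-pyran aminal 14 (not isolated)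
Conditions: 12, LiN(iPr)2 (3.3 equiv), THF, −78 °C; add 6 (pre-treated with LiN(SiMe3)2, 2.0 equiv, THF, −78 °C); −78 → −20 °C; AcOH; then PhMe, 80 °C
Reagents that add atoms: none
Why: Lateral (vinylogous) lithiation of the γ-methyl and Claisen-type C-acylation by ester 6 (Michael addition is blocked by the quaternary γ-carbon) give 13, whose (Z)-dienone tautomer is a 1-oxatriene that closes by thermal oxa-6π electrocyclisation to 14, and 1,4-elimination of Me2NH then gives the azaphilone chromophore (ring B) without touching any stereocentre.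

**Step 12**
Reactants: 15 (7S)-5-chloro-3-[(1E,3R,4S,5S)-3,4-dihydroxy-3,5-dimethylhept-1-en-1-yl]-7-hydroxy-7-methyl-6H-isochromene-6,8(7H)-dione
Product: 16 (7S,8R)-5-chloro-3-[(1E,3R,4S,5S)-3,4-dihydroxy-3,5-dimethylhept-1-en-1-yl]-7,8-dihydroxy-7-methyl-7,8-dihydro-6H-isochromen-6-one (target)
Conditions: Me4NBH(OAc)3 (3 equiv), MeCN/AcOH (1:1), −20 °C
Reagents that add atoms: none
Why: Hydroxyl-directed reduction, in which the borohydride bound to the C7 oxygen delivers hydride intramolecularly to the more ketone-like C8 carbonyl on the face of the C7–O bond, gives the trans-7,8-diol (8R).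

**Compound list**
1 | L-isoleucine, (2S,3S)-2-amino-3-methylpentanoic acid | CC[C@H](C)[C@H](N)C(=O)O | starting material
2 | (2S,3S)-2-hydroxy-3-methylpentanoic acid | CC[C@H](C)[C@H](O)C(=O)O | intermediate
3 | (2S,3S)-2-hydroxy-N-methoxy-N,3-dimethylpentanamide | CC[C@H](C)[C@H](O)C(=O)N(C)OC | intermediate
4 | (4S,5S)-4-hydroxy-5-methylhept-1-en-3-one | CC[C@H](C)[C@H](O)C(=O)C=C | intermediate
5 | (3R,4S,5S)-3,5-dimethylhept-1-ene-3,4-diol | CC[C@H](C)[C@H](O)[C@](C)(O)C=C | intermediate
6 | methyl (2E,4R,5S,6S)-4,5-dihydroxy-4,6-dimethyloct-2-enoate | CC[C@H](C)[C@H](O)[C@](C)(O)/C=C/C(=O)OC | intermediate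
7 | (S)-lactic acid | C[C@H](O)C(=O)O | starting material
8 | (2S,5S)-2-tert-butyl-5-methyl-1,3-dioxolan-4-one (cis) | C[C@@H]1O[C@H](C(C)(C)C)OC1=O | intermediate
9 | (2S,5R)-2-tert-butyl-5-methyl-5-(3-methylbut-2-enoyl)-1,3-dioxolan-4-one | CC(C)=CC(=O)[C@@]1(C)O[C@H](C(C)(C)C)OC1=O | intermediate
10 | (2S,5R)-2-tert-butyl-5-(2-chloro-3-methylbut-2-enoyl)-5-methyl-1,3-dioxolan-4-one | CC(C)=C(Cl)C(=O)[C@@]1(C)O[C@H](C(C)(C)C)OC1=O | intermediate
11 | (6S)-2-chloro-6-hydroxy-3,6-dimethylcyclohex-2-ene-1,5-dione | CC1=C(Cl)C(=O)[C@@](C)(O)C(=O)C1 | intermediate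
12 | (4Z,6S)-2-chloro-4-[(dimethylamino)methylidene]-6-hydroxy-3,6-dimethylcyclohex-2-ene-1,5-dione | CN(C)/C=C1/C(C)=C(Cl)C(=O)[C@@](C)(O)C1=O | intermediate
13 | (4Z,6S)-2-chloro-3-[(3E,5R,6S,7S)-5,6-dihydroxy-5,7-dimethyl-2-oxonon-3-en-1-yl]-4-[(dimethylamino)methylidene]-6-hydroxy-6-methylcyclohex-2-ene-1,5-dione | CC[C@H](C)[C@H](O)[C@](C)(O)/C=C/C(=O)CC1=C(Cl)C(=O)[C@@](C)(O)C(=O)/C1=C\N(C)C | intermediate
14 | (7S)-5-chloro-3-[(1E,3R,4S,5S)-3,4-dihydroxy-3,5-dimethylhept-1-en-1-yl]-1-(dimethylamino)-7-hydroxy-7-methyl-1H-isochromene-6,8(5H,7H)-dione (C1 and C5 epimers) | CC[C@H](C)[C@H](O)[C@](C)(O)/C=C/C1=CC2=C(C(N(C)C)O1)C(=O)[C@](C)(O)C(=O)C2Cl | intermediate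
15 | (7S)-5-chloro-3-[(1E,3R,4S,5S)-3,4-dihydroxy-3,5-dimethylhept-1-en-1-yl]-7-hydroxy-7-methyl-6H-isochromene-6,8(7H)-dione | CC[C@H](C)[C@H](O)[C@](C)(O)/C=C/C1=CC2=C(Cl)C(=O)[C@@](C)(O)C(=O)C2=CO1 | intermediate
16 | (7S,8R)-5-chloro-3-[(1E,3R,4S,5S)-3,4-dihydroxy-3,5-dimethylhept-1-en-1-yl]-7,8-dihydroxy-7-methyl-7,8-dihydro-6H-isochromen-6-one | CC[C@H](C)[C@H](O)[C@](C)(O)/C=C/C1=CC2=C(Cl)C(=O)[C@@](C)(O)[C@H](O)C2=CO1 | target

**Step count**
Total: 12 steps. Longest linear sequence: 7 steps (steps 1–5, 11, 12; the branch of steps 6–10, 11, 12 is equally long).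

**Three steps most likely to fail, each with one fallback**

Step 9 (vinylogous Dieckmann closure). The amide base may attack the acylal or the lithium dienolate may cyclise poorly. The fallback sets out from 10 and generates the dienolate without amide base. Soft enolisation of 10 (Me3SiOTf, Et3N, CH2Cl2, 0 °C) gives the trimethylsilyl dienol ether (2S,5R)-2-tert-butyl-5-[2-chloro-3-methyl-1-(trimethylsilyloxy)buta-1,3-dien-1-yl]-5-methyl-1,3-dioxolan-4-one F1. Catalytic Bu4N[Ph3SiF2] (THF, −40 °C → rt, then dilute HCl) then releases the naked dienolate, which closes onto the acylal with loss of pivalaldehyde. The route is rejoined at 11.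

Step 11 (lateral acylation and ring-B closure). The dianion of 12 may fail to acylate the dialkoxide of ester 6, or may add in Michael fashion. The fallback sets out from 5 and makes the C4–C3 bond by a vinylogous aldol. Cross-metathesis of 5 with crotonaldehyde (same Ru catalyst, CH2Cl2, 40 °C) gives the enal (2E,4R,5S,6S)-4,5-dihydroxy-4,6-dimethyloct-2-enal F2. The dianion of 12 (LiN(iPr)2, THF, −78 °C) adds 1,2 to F2 to give the allylic alcohol (4Z,6S)-2-chloro-4-[(dimethylamino)methylidene]-6-hydroxy-6-methyl-3-[(3E,5R,6S,7S)-2,5,6-trihydroxy-5,7-dimethylnon-3-en-1-yl]cyclohex-2-ene-1,5-dione F3 (both carbinol epimers). MnO2 (CH2Cl2, rt) oxidises only this secondary allylic alcohol to ketone 13. Warming in PhMe with a little AcOH (80 °C) closes 13 through 14, and the route is rejoined at 15.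

Step 12 (C8-selective reduction). Hydride may also reach the C6 carbonyl, which is likewise α to the C7 hydroxyl. The fallback sets out from 15 and reduces both ketones on purpose. NaBH4 with CeCl3·7H2O (MeOH, −40 °C) gives the triol (7S,8R)-5-chloro-3-[(1E,3R,4S,5S)-3,4-dihydroxy-3,5-dimethylhept-1-en-1-yl]-7-methyl-7,8-dihydro-6H-isochromene-6,7,8-triol F4 (C6 epimers). C8 is expected trans to the C7 hydroxyl by chelation, with hydride entering anti to the C7 methyl. DDQ (1.05 equiv, CH2Cl2, 0 °C) then re-oxidises only the C6 carbinol, because hydride abstraction there gives an aromatic 2-benzopyrylium-type cation, whereas abstraction at C8 does not. The route is rejoined at 16.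

**Further compounds**
F1 | step 9 | (2S,5R)-2-tert-butyl-5-[2-chloro-3-methyl-1-(trimethylsilyloxy)buta-1,3-dien-1-yl]-5-methyl-1,3-dioxolan-4-one (enol ether E/Z mixture) | CC(=C)C(Cl)=C(O[Si](C)(C)C)[C@@]1(C)O[C@H](C(C)(C)C)OC1=O
F2 | step 11 | (2E,4R,5S,6S)-4,5-dihydroxy-4,6-dimethyloct-2-enal | CC[C@H](C)[C@H](O)[C@](C)(O)/C=C/C=O
F3 | step 11 | (4Z,6S)-2-chloro-4-[(dimethylamino)methylidene]-6-hydroxy-6-methyl-3-[(3E,5R,6S,7S)-2,5,6-trihydroxy-5,7-dimethylnon-3-en-1-yl]cyclohex-2-ene-1,5-dione (carbinol epimers) | CC[C@H](C)[C@H](O)[C@](C)(O)/C=C/C(O)CC1=C(Cl)C(=O)[C@@](C)(O)C(=O)/C1=C\N(C)C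
F4 | step 12 | (7S,8R)-5-chloro-3-[(1E,3R,4S,5S)-3,4-dihydroxy-3,5-dimethylhept-1-en-1-yl]-7-methyl-7,8-dihydro-6H-isochromene-6,7,8-triol (C6 epimers) | CC[C@H](C)[C@H](O)[C@](C)(O)/C=C/C1=CC2=C(Cl)C(O)[C@@](C)(O)[C@H](O)C2=CO1
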